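**Assumptions (one line each)**
- The target SMILES has no stereocentres (Gancaonin G is achiral), so "single enantiomer" needs no stereocontrol.
- Prunetin (5,4'-dihydroxy-7-methoxyisoflavone) is a catalogue compound; if needed it can be made from genistein by selective 7-O-methylation (not counted).

**Retrosynthetic overview**
1. Target = 6-prenylprunetin; all three rings are bought intact in prunetin (1), so no ring is formed in the route.
2. C6-prenyl ⇒ C6-allyl plus olefin cross-metathesis with 2-methyl-2-butene.
3. C6-allyl ⇒ 5-O-allyl ether by aromatic Claisen rearrangement; the only free ortho position of the 5-oxygen is C6, so regiochemistry is fixed.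
4. The 4'-OH is carried as an allyl ether (installed in the same pot as the 5-O-allyl) and removed with Pd(0) before metathesis.
5. Forward: 1 + 2 → 3 → 4 → 5; 5 + 6 → 7.

**Route**

Step 1
Reactants: 1 prunetin (5-hydroxy-3-(4-hydroxyphenyl)-7-methoxy-4H-chromen-4-one); 2 allyl bromide
Product: 3, 7-methoxy-5-(allyloxy)-3-[4-(allyloxy)phenyl]-4H-chromen-4-one (prunetin 5,4'-di-O-allyl ether)
Conditions: allyl bromide (3 equiv), K2CO3 (4 equiv), DMF, 60 °C
Reagents that add atoms: allyl bromide, C=CCBr (two allyl groups incorporated)
Why: Williamson ether synthesis (SN2); excess electrophile in DMF alkylates both the free 4'-OH and the less reactive, hydrogen-bonded 5-OH; no stereocentre.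

Step 2
Reactants: 3 prunetin 5,4'-di-O-allyl ether
Product: 4, 6-allyl-5-hydroxy-7-methoxy-3-[4-(allyloxy)phenyl]-4H-chromen-4-one
Conditions: Eu(fod)3 (10 mol %), PhCl, 90–110 °C, Ar
Reagents that add atoms: none
Why: Eu(III)-catalysed aromatic Claisen ([3,3]) rearrangement; chelation of Eu to C4=O/5-O activates only the 5-O-allyl ether, which can migrate only to C6, while the unactivated 4'-O-allyl ether needs about 180 °C or more; no stereocentre.

Step 3
Reactants: 4, 6-allyl-4'-O-allyl compound
Product: 5, 6-allyl-5-hydroxy-3-(4-hydroxyphenyl)-7-methoxy-4H-chromen-4-one (6-allylprunetin)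
Conditions: Pd(PPh3)4 (5 mol %), K2CO3, MeOH–THF, rt
Reagents that add atoms: none
Why: Pd(0) O-deallylation (Tsuji–Trost type); the aryl allyl ether ionises to a π-allyl-Pd species that methoxide traps, whereas the C-allyl group has no leaving group and is untouched; no stereocentre.

Step 4
Reactants: 5, 6-allylprunetin; 6, 2-methyl-2-butene
Product: 7, Gancaonin G (5-hydroxy-3-(4-hydroxyphenyl)-7-methoxy-6-(3-methylbut-2-en-1-yl)-4H-chromen-4-one)
Conditions: Grubbs II (5 mol %), 2-methyl-2-butene (large excess, co-solvent), CH2Cl2, 40 °C, sealed tube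
Reagents that add atoms: 2-methyl-2-butene, CC=C(C)C (supplies the =C(CH3)2 terminus; =CH2 is lost as propene)
Why: Olefin cross-metathesis of a terminal allyl arene with 2-methyl-2-butene gives the trisubstituted prenyl alkene; free phenols and the chromone C2=C3 are inert to the Ru carbene, and the gem-dimethyl terminus means there is no E/Z issue or stereocentre.

**Compound list**
1 | Prunetin (5,4'-dihydroxy-7-methoxyisoflavone) | COc1cc2occ(-c3ccc(O)cc3)c(=O)c2c(O)c1 | starting material
2 | Allyl bromide | C=CCBr | starting material
3 | 5,4'-Bis(allyloxy)-7-methoxyisoflavone | COc1cc2occ(-c3ccc(OCC=C)cc3)c(=O)c2c(OCC=C)c1 | intermediate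
4 | 6-Allyl-4'-(allyloxy)-5-hydroxy-7-methoxyisoflavone | COc1cc2occ(-c3ccc(OCC=C)cc3)c(=O)c2c(O)c1CC=C | intermediate
5 | 6-Allyl-5,4'-dihydroxy-7-methoxyisoflavone | COc1cc2occ(-c3ccc(O)cc3)c(=O)c2c(O)c1CC=C | intermediate
6 | 2-Methyl-2-butene | CC=C(C)C | starting material
7 | Gancaonin G (achiral) | COc1cc2occ(-c3ccc(O)cc3)c(=O)c2c(O)c1CC=C(C)C | target

**Totals**
Total steps: 4. Longest linear sequence: 4.

**Three steps most likely to fail, with fallbacks**
1. Step 2 (Claisen): risks are incomplete conversion, partial 4'-O-allyl migration if heated too hard, or some C8 product by Claisen–Cope.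
 Fallback: drop the sigmatropic approach. Acetylate the 4'-OH of prunetin, iodinate at C6 ortho to the free 5-OH (BnMe3N·ICl2, CaCO3, CH2Cl2–MeOH), then Pd-couple with prenyl-Bpin (Suzuki) or prenyl-SnBu3 (Stille) and deacetylate with K2CO3/MeOH.
2. Step 4 (cross-metathesis): risks are Ru-H isomerisation of the allyl to a propenyl arene or stalled conversion with the free phenols.
 Fallback: avoid metathesis by making the 5-O-(1,1-dimethylallyl) ether instead (Cu-catalysed O-propargylation with a 2-methylbut-3-yn-2-yl carbonate, then Lindlar reduction). Its [3,3] shift delivers the prenyl group directly at C6.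
3. Step 1 (bis-allylation): risks are sluggish alkylation of the chelated 5-OH or competing C-allylation.
 Fallback: differentiate the phenols. Selectively acetylate the 4'-OH (Ac2O, pyridine), then allylate the 5-OH by Mitsunobu reaction (allyl alcohol, PPh3, DIAD). Continue with Claisen and metathesis, and finish with K2CO3/MeOH deacetylation in place of the Pd step.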